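## The problem

Compound 18 is an achiral triaryl system. A central benzene (ring A) carries a 4-hydroxybenzoyl group (ring B) and, through a saturated three-carbon chain, a 4-hydroxyphenyl group (ring C). There is no ring fusion and no stereocenter, so the whole difficulty lies in the substitution pattern of ring A. Ring A is 1,2,4,5-tetrasubstituted: OMe at C1, OH at C3, the aroyl carbon at C4 and the chain at C6, with hydrogen at C2 and C5. Its two oxygens must be told apart (one methyl ether, one free phenol) beside two further free phenols on rings B and C. The only intrinsic difference is that the C3 oxygen is ortho to the ketone and chelated, while the C1 oxygen is not. The phenols are electron-rich and easily C-alkylated or oxidised, and the diaryl ketone can be reduced, so the end of the route should be short and non-reductive. The feature that suggests the key step is that the two unsubstituted carbons, C2 and C5, are para to each other, with oxygen-bearing C3 and acyl-bearing C4 between them on one side and oxygen-bearing C1 next to carbon-bearing C6 on the other. A 4-alkoxy-5-acyl-2-pyranone leaves exactly this pattern (its C3 to C6 become C2 to C5 once the lactone bridge departs as CO2), a 1-alkoxyalkyne supplies C1 and C6, and the polarity fits: acceptor on the diene, donor on the alkyne.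

## Retrosynthesis

**18 from 17.** Only three O–C bonds are cut: the methyl ether at the C3 oxygen and the two benzyl ethers on rings B and C. Benzyl is chosen for the outer phenols because it survives the amide bases and the thermal step. Methyl is chosen at C3 because the pyranone route delivers it for free and because chelation to the ketone lets BCl3 remove it selectively. The neighbouring option, hydrogenolysis followed by a separate demethylation, costs a step and exposes the ketone to hydrogen. The forward reaction must spare the unchelated C1 methyl ether.

**17 from 9 and 15 (key disconnection).** The bonds C1–C2 and C5–C6 of ring A are cut, and a CO2 bridge is added back between C2 and C5, which leads to pyranone 9 and ynol ether 15 by way of the bridged lactone 16. The obvious neighbour is the aryl–carbonyl cut (Friedel–Crafts acylation of a resorcinol diether). It is shorter on paper, but it leaves the regiochemistry to directing effects among three activated rings and needs a Lewis acid beside benzyl ethers. The other neighbour, cutting C3–C4 and C5–C6, is weighed below as Alternative 2. The pyranone cut removes ring A altogether: 9 holds ring B and a heterocycle, 15 holds ring C and a linear chain. The forward step must deliver one orientation (chain carbon to pyranone C6), must prefer the carbon diene over the aroyl enone, and must run at a temperature the ynol ether tolerates.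

**9 from 7 and 6.** The lactone acyl–oxygen bond is cut first, which gives the hydroxymethylene ketone 8, the hydrolysis product of enaminone 7. Then the bond from C4 of the chain to the one-carbon unit is cut, giving keto enoate 6. Formylating a 3,5-diketo ester instead would offer two active methylenes and would need a later O-methylation of a 4-hydroxypyranone. In 6 the C3 oxygen is already a methyl enol ether, only one CH2 is acidic, and the E double bond holds the ester next to the arm that will carry the new oxygen. The forward steps need lactonization through the formyl oxygen and survival of the enol ether in acid.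

**6 from 3 and 4; 3 from 1.** The bond between the ketone carbon and the CH2 group is cut, a vinylogous Claisen acylation of dienolate 5 (from enoate 3) with acid chloride 4. Enoate 3 is the methyl enol ether of methyl acetoacetate 1. This arm therefore rests on two commercial compounds. The forward reaction needs γ-selectivity and a product that does not cyclise before the next step.

**15 from 12 and 13; 12 from 10.** The C(sp3)–C(sp) bond between the chain and the alkyne is cut. The nucleophile is lithium methoxyethynide 14, made in the flask from chloroacetal 13. The electrophile is iodide 12, reached from the commercial phenol alcohol 10 through benzyl ether 11. Oxygenating a preformed terminal alkyne has far less precedent than alkylating 14. The forward step needs substitution to outrun elimination and a non-acidic isolation.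

## Roads not taken

**Alternative 1:** The chain is cut between its first and second carbon, and a temporary bond from the C1 oxygen to the benzylic chain carbon next to ring C turns the target into a flavan.
- Forward step: the hydroxymethyl ketone A1 would lose water on heating to the ortho-quinone methide A2, which the silyl-protected vinylphenol A3 traps in a hetero-Diels–Alder reaction to give the racemic chroman A4. Its stereocenter is irrelevant, because hydrogenolysis of the benzylic C–O bond, methylation of the freed C1 phenol and desilylation follow.
- Merits: ring A is bought and not built, the chain and both aryl ends are joined in one convergent step, and the chelated C3 phenol protects itself during methylation.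
- Weak points: A1 needs a regioselective mono-hydroxymethylation of a dihydroxybenzophenone. A2 bears an acyl group, forms only at high temperature and can dimerise, while A3 polymerises under the same conditions. The reductive opening of A4 must cleave a benzylic ether beside a diaryl ketone that is itself reducible. Three steps follow the key step.
- Comparison: in raw-material cost and convergence this road is better than the pyranone route, which must first make two special cycloaddition partners. The chosen plan sets against it a one-step, non-reductive end game and a ring A pattern fixed by the cycloaddition and not by the selectivity of an aromatic substitution.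

**Alternative 2:** Ring A is cut at C3–C4 and C5–C6, the complementary Diels–Alder dissection, in which a doubly oxygenated diene supplies C3, C2, C1 and C6 and an ynone supplies C4 and C5.
- Forward step: the silyl ketene acetal diene A5 would add to the aryl ethynyl ketone A6, with the chain-bearing diene terminus on the alkyne β-carbon. Loss of methanol from the adduct gives A7, the bis(benzyl ether) of the target.
- Merits: normal electron demand with a very reactive diene, mild temperature and a well-established orientation. The two ring A oxygens emerge already differentiated, so only debenzylation remains. In this respect the road is at least as good as the chosen plan, which needs a selective demethylation.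
- Weak points: A5 carries a substituent on its reacting terminus. Making it requires γ-alkylation of dienolate 5 with iodide 12, where α-alkylation normally dominates, and the enol silylation gives geometric mixtures of which only one isomer reaches the s-cis conformation easily. A6 is a terminal ynone prone to polymerisation and to open-chain Mukaiyama–Michael addition. The mixed methyl silyl ketal of the adduct can aromatise by losing either methanol or silanol.
- Comparison: the chosen plan sets against the shorter end game two unsubstituted reacting termini (pyranone C3 and C6), an aromatisation that can go only one way (loss of CO2), and partners that are each made by closely precedented reactions.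

**Alternative 3:** The cut is the C4–C5 bond of ring A, made by an aldol-type folding of a polyketide chain that is stored as a 4-pyranone.
- Forward step: hydroxide would open pyranone A8 to the tricarbonyl enaminone A9. Its carbanion at C4 attacks the aminomethylene carbon (C5, a masked aldehyde), amine is expelled, and the ring aromatises to the resorcinol A10. Methylation of the unchelated C1 phenol and debenzylation would finish.
- Merits: no special reagents are needed. The folding is well defined, since the other doubly activated carbanion (C2) could only close a four-membered ring. The selective O-methylation of the unchelated phenol of a 2,4-dihydroxybenzophenone is more firmly established than the BCl3 discrimination used in the chosen plan.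
- Weak points: A8 is the most elaborate precursor of all four strategies, since a 2-aryl-6-alkyl-4-pyranone must be built and then aminomethylenated at a weakly acidic, hindered side-chain methylene. In hot hydroxide A9 can suffer retro-Claisen cleavage or premature hydrolysis of the vinylogous amide. Two steps follow the ring closure.
- Comparison: the chosen plan is shorter overall and forms ring A under neutral thermal conditions without polycarbonyl intermediates. It pays for this with a less routine final deprotection.

Key step: step 8

Assumption: compounds 7 and 8 are written without a defined geometry at the C4=C5 double bond, a push–pull alkene of low rotational barrier; only the E geometry of the C2=C3 enoate matters for ring closure.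

## Route

Step 1
Reactants: 1 methyl acetoacetate
Product: 3 methyl (E)-3-methoxybut-2-enoate, via methyl 3,3-dimethoxybutanoate 2 (not isolated)
Conditions: HC(OMe)3 (1.1 equiv), H2SO4 (cat.), MeOH, rt; then distillation
Reagents that add atoms: trimethyl orthoformate, COC(OC)OC
Why: Acid-catalysed ketalization of the ketone and loss of methanol on distillation give the conjugated enol ether (enol ether formation of a β-keto ester); the E isomer is the thermodynamic product and places the C4 methyl cis to the ester.

Step 2
Reactants: 3 methyl (E)-3-methoxybut-2-enoate; 4 4-(benzyloxy)benzoyl chloride
Product: 6 methyl (2E)-5-[4-(benzyloxy)phenyl]-3-methoxy-5-oxopent-2-enoate, via lithium 1,3-dimethoxybuta-1,3-dien-1-olate 5 (not isolated)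
Conditions: 3 (2.1 equiv), LiN(iPr)2 (2.1 equiv), THF, −78 °C; 4 (1 equiv), −78 °C; AcOH, −78 °C
Reagents that add atoms: none
Why: LiN(iPr)2 deprotonates the C4 methyl to the dienolate 5, whose γ-carbon attacks the acid chloride (vinylogous Claisen acylation, as with dienolates of β-alkoxy enoates and dioxinones); two equivalents of dienolate are used because 6 is more acidic than 3, and the cold acidic quench keeps the product enolate from closing onto the ester.

Step 3
Reactants: 6 methyl (2E)-5-[4-(benzyloxy)phenyl]-3-methoxy-5-oxopent-2-enoate
Product: 7 methyl (2E)-4-[4-(benzyloxy)benzoyl]-5-(dimethylamino)-3-methoxypenta-2,4-dienoate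
Conditions: Me2NCH(OMe)2 (1.5 equiv), toluene, 60 °C
Reagents that add atoms: N,N-dimethylformamide dimethyl acetal, COC(OC)N(C)C
Why: The C4 methylene, flanked by the aryl ketone and the vinylogous ester, is the only acidic CH2 of 6, so aminomethylenation of this active methylene by the amide acetal can occur at one site only and also blocks later enolization of the ketone towards C4.

Step 4
Reactants: 7 methyl (2E)-4-[4-(benzyloxy)benzoyl]-5-(dimethylamino)-3-methoxypenta-2,4-dienoate
Product: 9 5-[4-(benzyloxy)benzoyl]-4-methoxy-2H-pyran-2-one, via methyl (2E)-4-[4-(benzyloxy)benzoyl]-5-hydroxy-3-methoxypenta-2,4-dienoate 8 (not isolated)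
Conditions: AcOH, H2O (3 equiv), 60 °C
Reagents that add atoms: water, O
Why: Aqueous acid hydrolyses the vinylogous amide to the hydroxymethylene ketone 8, whose terminal enol oxygen (the site at which α-formyl ketones are O-acylated) attacks the cis ester in a 6-exo-trig acyl substitution with loss of methanol, the lactonization that turns formylacetic and aminomethylene glutaconic esters into 2-pyranones; the acid keeps the released dimethylamine protonated, away from C6 of the product, and is mild enough that the vinylogous carbonate methyl ether should survive.

Step 5
Reactants: 10 3-(4-hydroxyphenyl)propan-1-ol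
Product: 11 3-[4-(benzyloxy)phenyl]propan-1-ol
Conditions: BnBr (1.05 equiv), K2CO3, acetone, reflux
Reagents that add atoms: benzyl bromide, BrCc1ccccc1
Why: Williamson ether synthesis; K2CO3 deprotonates only the phenol and not the primary alcohol, so benzylation is chemoselective for the phenolic oxygen.

Step 6
Reactants: 11 3-[4-(benzyloxy)phenyl]propan-1-ol
Product: 12 1-(benzyloxy)-4-(3-iodopropyl)benzene
Conditions: I2, PPh3, imidazole, CH2Cl2, 0 °C to rt
Reagents that add atoms: iodine, II
Why: Appel-type iodination of a primary alcohol through the alkoxyphosphonium iodide (SN2); the benzyl ether is inert under these neutral conditions.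

Step 7
Reactants: 13 2-chloro-1,1-dimethoxyethane; 12 1-(benzyloxy)-4-(3-iodopropyl)benzene
Product: 15 1-(benzyloxy)-4-(5-methoxypent-4-yn-1-yl)benzene, via lithium methoxyethynide 14 (not isolated)
Conditions: 13 (1.5 equiv), LiNEt2 (4.5 equiv, from n-BuLi and Et2NH), THF, 0 °C; then 12 (1 equiv), DMPU, 0 °C to rt; basic work-up, Et3N-deactivated silica
Reagents that add atoms: none
Why: Three equivalents of LiNEt2 convert the chloroacetal by two eliminations (methanol, then HCl) and deprotonation into the acetylide 14, which is alkylated by the primary iodide in the dipolar cosolvent (SN2 alkylation of a lithium alkoxyacetylide, a known one-flask route to 1-methoxyalkynes); the methoxy group has no β-hydrogen, so the product cannot fragment to a ketene by a retro-ene path and should tolerate the heat of step 8.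

Step 8
Reactants: 9 5-[4-(benzyloxy)benzoyl]-4-methoxy-2H-pyran-2-one; 15 1-(benzyloxy)-4-(5-methoxypent-4-yn-1-yl)benzene
Product: 17 [4-(benzyloxy)phenyl]{5-[3-(4-(benzyloxy)phenyl)propyl]-2,4-dimethoxyphenyl}methanone, via the racemic 2-oxabicyclo[2.2.2]octa-5,7-dien-3-one cycloadduct 16 (not isolated)
Conditions: 15 (2 equiv), toluene, 120 °C, sealed tube, base-washed glassware
Reagents that add atoms: none
Why: The ynol ether is an electron-rich, polarized 2π partner with its largest HOMO coefficient on the chain-bearing carbon, and the pyranone is an electron-poor diene whose C6 is both the β-carbon of the aroyl enone and the δ-carbon of the lactone dienoate, so an asynchronous inverse-electron-demand [4+2] addition should join the chain carbon to pyranone C6 and the methoxy carbon to pyranone C3. This closes the six-membered carbocycle by cycloaddition (two C–C bonds, C1–C2 and C5–C6 of ring A) and gives the bridged lactone 16. Lactone 16 then expels CO2 by a retro-[4+2] reaction, and because the 2π partner was an alkyne the product is a benzene, so gas loss and aromatization make the sequence irreversible. The closest known reactions are the additions of ynamines, alkoxyalkynes and ketene acetals to 5-acyl- and 5-alkoxycarbonyl-2-pyranones, which give benzenes with this orientation. No stereocenter is set, since the two bridgehead centres of racemic 16 become aromatic carbons. The step needs regioselectivity and periselectivity: the first is secured by the matched polarization, reinforced by the 4-methoxy group, which makes C3 the electron-rich end that pairs with the oxocarbenium-like alkyne carbon; the second by the fact that any adduct formed through the aroyl oxygen can revert whereas loss of CO2 cannot. Acid-free conditions without a Lewis acid keep the ynol ether from hydration and from carbonyl–alkyne metathesis with the ketone.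

Step 9
Reactants: 17 [4-(benzyloxy)phenyl]{5-[3-(4-(benzyloxy)phenyl)propyl]-2,4-dimethoxyphenyl}methanone
Product: 18 (4-hydroxyphenyl){2-hydroxy-5-[3-(4-hydroxyphenyl)propyl]-4-methoxyphenyl}methanone
Conditions: BCl3 (6 equiv), C6HMe5 (6 equiv), CH2Cl2, −78 to 0 °C; then MeOH, aq. NaHCO3
Reagents that add atoms: none
Why: BCl3 binds the ketone oxygen and the ortho (C3) methoxy oxygen in a six-membered chelate and cleaves that methyl ether selectively (chelation-controlled demethylation ortho to a carbonyl), and it cleaves both benzyl ethers while pentamethylbenzene traps the benzyl cations; the unchelated C1 methyl ether, para to the carbonyl, should survive at or below 0 °C.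

## Compound list

1 | methyl acetoacetate (methyl 3-oxobutanoate) | CC(=O)CC(=O)OC | starting material
2 | methyl 3,3-dimethoxybutanoate | COC(C)(OC)CC(=O)OC | intermediate
3 | methyl (E)-3-methoxybut-2-enoate | CO/C(C)=C/C(=O)OC | intermediate
4 | 4-(benzyloxy)benzoyl chloride | O=C(Cl)c1ccc(OCc2ccccc2)cc1 | starting material
5 | lithium 1,3-dimethoxybuta-1,3-dien-1-olate | [Li+].C=C(OC)C=C([O-])OC | intermediate
6 | methyl (2E)-5-[4-(benzyloxy)phenyl]-3-methoxy-5-oxopent-2-enoate | CO/C(CC(=O)c1ccc(OCc2ccccc2)cc1)=C/C(=O)OC | intermediate
7 | methyl (2E)-4-[4-(benzyloxy)benzoyl]-5-(dimethylamino)-3-methoxypenta-2,4-dienoate | CO/C(=C/C(=O)OC)C(=CN(C)C)C(=O)c1ccc(OCc2ccccc2)cc1 | intermediate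
8 | methyl (2E)-4-[4-(benzyloxy)benzoyl]-5-hydroxy-3-methoxypenta-2,4-dienoate | CO/C(=C/C(=O)OC)C(=CO)C(=O)c1ccc(OCc2ccccc2)cc1 | intermediate
9 | 5-[4-(benzyloxy)benzoyl]-4-methoxy-2H-pyran-2-one | COc1cc(=O)occ1C(=O)c1ccc(OCc2ccccc2)cc1 | intermediate
10 | 3-(4-hydroxyphenyl)propan-1-ol | OCCCc1ccc(O)cc1 | starting material
11 | 3-[4-(benzyloxy)phenyl]propan-1-ol | OCCCc1ccc(OCc2ccccc2)cc1 | intermediate
12 | 1-(benzyloxy)-4-(3-iodopropyl)benzene | ICCCc1ccc(OCc2ccccc2)cc1 | intermediate
13 | 2-chloro-1,1-dimethoxyethane (chloroacetaldehyde dimethyl acetal) | COC(CCl)OC | starting material
14 | lithium methoxyethynide | [Li+].[C-]#COC | intermediate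
15 | 1-(benzyloxy)-4-(5-methoxypent-4-yn-1-yl)benzene | COC#CCCCc1ccc(OCc2ccccc2)cc1 | intermediate
16 | 6-[4-(benzyloxy)benzoyl]-7-{3-[4-(benzyloxy)phenyl]propyl}-5,8-dimethoxy-2-oxabicyclo[2.2.2]octa-5,7-dien-3-one (racemic; one enantiomer written) | O=C1O[C@@H]2C(C(=O)c3ccc(OCc4ccccc4)cc3)=C(OC)[C@H]1C(OC)=C2CCCc5ccc(OCc6ccccc6)cc5 | intermediate
17 | [4-(benzyloxy)phenyl]{5-[3-(4-(benzyloxy)phenyl)propyl]-2,4-dimethoxyphenyl}methanone | COc1cc(OC)c(C(=O)c2ccc(OCc3ccccc3)cc2)cc1CCCc1ccc(OCc2ccccc2)cc1 | intermediate
18 | (4-hydroxyphenyl){2-hydroxy-5-[3-(4-hydroxyphenyl)propyl]-4-methoxyphenyl}methanone | COc1cc(O)c(C(=O)c2ccc(O)cc2)cc1CCCc1ccc(O)cc1 | target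

## Step count and least certain steps

Total: 9 steps. Longest linear sequence: 6 steps (1, 2, 3, 4, 8, 9); the ynol ether arm (steps 5, 6, 7) joins at step 8.

**Step 8 (key step).** The most likely failure is a cycloaddition that is too slow at a temperature the ynol ether tolerates. The 4-methoxy group donates into the pyranone and raises its LUMO, so oligomerisation of the ynol ether or addition across the aroyl enone could outrun ring formation. Fallback: ring A is then taken from a preformed resorcinol diether. From 12, cross-coupling with commercial 2,4-dimethoxyphenylmagnesium bromide (Fe(acac)3 cat., TMEDA, THF, 0 °C) gives 1-{3-[4-(benzyloxy)phenyl]propyl}-2,4-dimethoxybenzene F1. Friedel–Crafts acylation of F1 with 4 (SnCl4, CH2Cl2, −20 °C) at C5, para to one methoxy group and ortho to the other and far more activated than any position of ring C, rejoins the route at 17.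

**Step 2.** The most likely failure is loss of site control in the acylation (attack through the α-carbon or through oxygen), or premature lactonization of the product enolate through the ketone oxygen onto the cis ester, because the reaction runs under strongly basic conditions and the product is more acidic than the starting enoate. Fallback: from 3, LiN(iPr)2 and Me3SiCl give [(1,3-dimethoxybuta-1,3-dien-1-yl)oxy]trimethylsilane F2. This neutral vinylogous silyl ketene acetal is acylated at its terminal carbon by 4 in CH2Cl2 (−78 °C to rt), a known reaction of 1-alkoxy-1-silyloxydienes with acid chlorides in which no enolate is present. Aqueous work-up rejoins the route at 6.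

**Step 4.** The most likely failure is hydrolytic loss of the enol ether methyl group together with the vinylogous amide, since both are acid-labile enol derivatives. Fallback: the hydrolysis is then driven to completion on purpose. From 7, 2 M HCl in THF at reflux removes both groups, and the chain closes to 5-[4-(benzyloxy)benzoyl]-4-hydroxy-2H-pyran-2-one F3. O-Methylation of F3 with Me2SO4 and K2CO3 in acetone, the standard way to 4-methoxy-2-pyranones, rejoins the route at 9.

**Step 9.** The most likely failure is Friedel–Crafts benzylation of the three electron-rich rings by the benzyl cations released, or cleavage of the C1 methyl ether if the temperature must be raised to finish the debenzylation. Fallback: the two tasks are separated. From 17, hydrogenolysis (H2, 1 atm, Pd/C, EtOAc, rt) removes both benzyl groups without cationic intermediates and gives (4-hydroxyphenyl){5-[3-(4-hydroxyphenyl)propyl]-2,4-dimethoxyphenyl}methanone F4. BCl3 (3 equiv, CH2Cl2, 0 °C) then only has to perform the chelation-controlled demethylation of F4, which rejoins the route at 18.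

## Further compounds

F1 | step 8 | 1-{3-[4-(benzyloxy)phenyl]propyl}-2,4-dimethoxybenzene | COc1ccc(CCCc2ccc(OCc3ccccc3)cc2)c(OC)c1
F2 | step 2 | [(1,3-dimethoxybuta-1,3-dien-1-yl)oxy]trimethylsilane | C=C(OC)C=C(OC)O[Si](C)(C)C
F3 | step 4 | 5-[4-(benzyloxy)benzoyl]-4-hydroxy-2H-pyran-2-one | O=c1cc(O)c(C(=O)c2ccc(OCc3ccccc3)cc2)co1
F4 | step 9 | (4-hydroxyphenyl){5-[3-(4-hydroxyphenyl)propyl]-2,4-dimethoxyphenyl}methanone | COc1cc(OC)c(C(=O)c2ccc(O)cc2)cc1CCCc1ccc(O)cc1
A1 | alternative 1 | [2,4-dihydroxy-5-(hydroxymethyl)phenyl][4-(triisopropylsilyloxy)phenyl]methanone | OCc1cc(C(=O)c2ccc(O[Si](C(C)C)(C(C)C)C(C)C)cc2)c(O)cc1O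
A2 | alternative 1 | 3-hydroxy-6-methylidene-4-[4-(triisopropylsilyloxy)benzoyl]cyclohexa-2,4-dien-1-one | C=C1C=C(C(=O)c2ccc(O[Si](C(C)C)(C(C)C)C(C)C)cc2)C(O)=CC1=O
A3 | alternative 1 | triisopropyl(4-vinylphenoxy)silane | C=Cc1ccc(O[Si](C(C)C)(C(C)C)C(C)C)cc1
A4 | alternative 1 | racemic 7-hydroxy-6-[4-(triisopropylsilyloxy)benzoyl]-2-[4-(triisopropylsilyloxy)phenyl]chroman | Oc1cc2OC(c3ccc(O[Si](C(C)C)(C(C)C)C(C)C)cc3)CCc2cc1C(=O)c1ccc(O[Si](C(C)C)(C(C)C)C(C)C)cc1
A5 | alternative 2 | {[7-(4-(benzyloxy)phenyl)-1,3-dimethoxyhepta-1,3-dien-1-yl]oxy}trimethylsilane (double-bond geometry as formed) | COC(O[Si](C)(C)C)=CC(OC)=CCCCc1ccc(OCc2ccccc2)cc1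
A6 | alternative 2 | 1-[4-(benzyloxy)phenyl]prop-2-yn-1-one | C#CC(=O)c1ccc(OCc2ccccc2)cc1
A7 | alternative 2 | [4-(benzyloxy)phenyl]{5-[3-(4-(benzyloxy)phenyl)propyl]-2-hydroxy-4-methoxyphenyl}methanone | COc1cc(O)c(C(=O)c2ccc(OCc3ccccc3)cc2)cc1CCCc1ccc(OCc2ccccc2)cc1
A8 | alternative 3 | 2-[4-(benzyloxy)phenyl]-6-{5-[4-(benzyloxy)phenyl]-1-(dimethylamino)pent-1-en-2-yl}-4H-pyran-4-one | O=c1cc(-c2ccc(OCc3ccccc3)cc2)oc(C(=CN(C)C)CCCc2ccc(OCc3ccccc3)cc2)c1
A9 | alternative 3 | 1,9-bis[4-(benzyloxy)phenyl]-6-[(dimethylamino)methylidene]nonane-1,3,5-trione | O=C(CC(=O)CC(=O)C(=CN(C)C)CCCc1ccc(OCc2ccccc2)cc1)c1ccc(OCc2ccccc2)cc1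
A10 | alternative 3 | [4-(benzyloxy)phenyl]{5-[3-(4-(benzyloxy)phenyl)propyl]-2,4-dihydroxyphenyl}methanone | Oc1cc(O)c(C(=O)c2ccc(OCc3ccccc3)cc2)cc1CCCc1ccc(OCc2ccccc2)cc1
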